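**One-step world.** In a one-step world, where substrate meets a steady amount of coupling partner to give mono adduct and stops there, the logarithm of substrate falls on a straight line (the pseudo-first-order picture), so you can count time per power of ten.

common to all: substrate 0.10 M

| charge | coupling partner | remark | time |
|---|---|---|---|
| Saturday's | 0.28 M (fed, over 3.0 min) | run made earlier |  |
| Thursday's | 0.44 M (fed, over 3.0 min) | run made earlier |  |
| flask | 0.200 M (fed, over 3.0 min) |  | 1.5 h |

| run | time / min | mono adduct / % | substrate / % |
|---|---|---|---|
| Saturday's | 6.00 | 23.5 | 67.9 |
| Saturday's | 10.0 | 29.7 | 52.2 |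
| Saturday's | 15.0 | 32.2 | 36.9 |
| Saturday's | 25.0 | 32.2 | 22.9 |
| Saturday's | 40.0 | 28.6 | 12.6 |
| Saturday's | 80.0 | 22.4 | 0.7 |
| Thursday's | 6.00 | 30.9 | 56.7 |
| Thursday's | 10.0 | 36.7 | 37.1 |
| Thursday's | 15.0 | 37.4 | 23.3 |
| Thursday's | 25.0 | 35.0 | 8.8 |
| Thursday's | 40.0 | 29.2 | 4.9 |
| Thursday's | 80.0 | 14.0 | 0.4 |

(each reading ± 1 percentage point)



- the best time, 1.5 h at the latest, for mono adduct
- the amount of mono adduct, in percent of the substrate charged, at that time

**Decade time.** Saturday's reading at 15.0 min gives 34.6 min per power of ten, and Thursday's at 15.0 min gives 23.7 min. The ratio of these times, 1.46, stands near the ratio of the charges, 1.57, so I scale inversely with charge. That gives this flask 0.839 h as its decade time, the time in which substrate falls by a power of ten.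

**The ladder.** The feed lasts 3.0 min, short against the decade time, so count the partner as charged at once. Next comes the peak. Saturday's two highest readings of mono adduct stand 0.433 and 0.640 powers down in substrate, and Thursday's stand 0.431 and 0.633 down. I therefore expect this flask's peak at 0.5 of a decade time, 0.419 h, inside the limit. Slower than the decade time is the late fall of mono adduct: Thursday's last readings fall at a pace of a power of ten in 2.09 h, so I expect a broad top.

**Peak height.** A straight line through the highest readings of the two runs, logarithm against logarithm of charge, gives me 28.8% for this flask.

**The forecast.** It says 0.5 h and 29.5%, later than my time: “The maximum is broad, so the time is less certain than the yield.”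

**The result.** The flask peaks at 0.382 h with 27.5%, earlier than the forecast.

    coupling partner + mono adduct → bis adduct (k = 0.00230 /M/s)
    coupling partner + tris adduct → tetra adduct (k = 0.00610 /M/s)
    substrate + coupling partner → mono adduct (k = 0.00530 /M/s)
    coupling partner ⇌ dormant form (K = 0.790, k = 0.00110 /s)
    substrate + mono adduct → side product (k = 0.00970 /M/s)
    coupling partner + bis adduct → tris adduct (k = 0.0320 /M/s)

**Decade again.** This flask holds 27.2% of mono adduct at 0.306 h and 27.2% at 0.478 h. At the best time this flask holds 35.8% of its substrate, which is 0.857 h per power of ten, beside the decade time of 0.839 h. Scaled to the neighbour flask with 0.12 M of coupling partner, the decade time becomes 1.40 h. That neighbour holds 13.5% of its substrate at 1.50 h, which is 1.72 h per power of ten.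

All runs were generated by integration for substances that don't exist; noise was put on by code.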